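Numbering: ring C1–C10 with alkenes C1=C10 and C4=C5 (both cis within the ring, E by the sequence rules); lactone oxygen on C6; C7 carries C11(=C13H2)–C12(=O); acrylate oxygen on C8; C14 (CH2OAc) on C10; C15 (CHO) on C4.
Retrosynthesis: the C13 methylene, the O8 and O14 acyl groups and the C15 aldehyde are removed first; then C5–C6 and O6–C12 are cut together; then C7–C8 (aldol), C1=C10 (Wittig) and C3–C4 (carbocupration).
Enabling feature: C6 is an allylic carbinol carbon between the C4=C5 alkene and stereocentre C7, and its oxygen is 1,4 to the C12 carboxyl, so a C5 alkenyl-metal adding to a C6 aldehyde closes the ten-membered ring and the new alkoxide closes the γ-lactone.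
Forward: the C5→C8 chain is built linearly, the C6/C7/C11/C12 succinate unit is joined by aldol, ring C1–C10 and the lactone ring then arise in one operation, and α-methylenation plus ester and oxidation-level adjustments finish.
Stereochemistry: C7 and C8 from a thiazolidinethione-controlled syn aldol; C6 from Felkin–Anh addition in the ring closure (trans-fused lactone); C4=C5 from syn-carbocupration/iodination and C1=C10 from an E-selective stabilised-ylide Wittig reaction, both carried unchanged through the ring closure.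

Key step: step 15

Remark: locants C1–C15 in names and comments are the skeleton locants defined above; the C7 descriptor reads S while O8 bears silicon in the ring compounds and R otherwise, with no change in spatial arrangement; the bromoacetal, the hydroxypropylphosphonium salt, the thiazolidinethione, methyl succinyl chloride and ethyl 2-(hydroxymethyl)acrylate are taken as commercial.

Step 1
Reactants: 1 prop-2-yn-1-ol (propargyl alcohol)
Product: 2 1-methoxy-4-[(prop-2-yn-1-yloxy)methyl]benzene (propargyl PMB ether)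
Conditions: NaH, 4-methoxybenzyl chloride, tetrabutylammonium iodide (Bu4NI, cat.), THF/DMF, 0 °C → rt
Reagents that add atoms: 4-methoxybenzyl chloride, COc1ccc(CCl)cc1
Why: Williamson ether synthesis, the sodium alkoxide displacing chloride from the benzylic halide under iodide catalysis; no stereocentre is involved.

Step 2
Reactants: 2 1-methoxy-4-[(prop-2-yn-1-yloxy)methyl]benzene; 3 2-(2-bromoethyl)-1,3-dioxolane
Product: 7 2-[(3E)-4-iodo-3-{[(4-methoxybenzyl)oxy]methyl}but-3-en-1-yl]-1,3-dioxolane (iodine cis to the dioxolanylethyl chain), via Grignard reagent 4 (not isolated), via alkylcopper reagent 5 (not isolated), via alkenylcopper adduct 6 (not isolated)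
Conditions: 3, Mg, THF, 25 °C; CuBr·SMe2 (1.0 equiv), THF, −45 °C; 2, −45 → −20 °C; I2, THF, −78 → 0 °C
Reagents that add atoms: iodine, II
Why: Normant syn-carbocupration of a terminal alkyne, in which the alkyl group goes to the substituted carbon C4 and copper to the terminal carbon C5 on the same side (THF as donor solvent disfavours ether-directed reverse addition), followed by iodinolysis with retention, which places iodine cis to the new C3 chain and so fixes the (E) geometry of C4=C5.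

Step 3
Reactants: 7 2-[(3E)-4-iodo-3-{[(4-methoxybenzyl)oxy]methyl}but-3-en-1-yl]-1,3-dioxolane
Product: 8 (4E)-5-iodo-4-{[(4-methoxybenzyl)oxy]methyl}pent-4-enal (C1–C5 aldehyde)
Conditions: 1 M HCl, THF, rt
Reagents that add atoms: water, O
Why: Acid-catalysed hydrolysis of the dioxolane acetal; the alkenyl iodide and the PMB ether are stable to dilute aqueous acid at room temperature.

Step 4
Reactants: 9 (3-hydroxypropyl)triphenylphosphonium bromide
Product: 10 triphenyl{3-[(triethylsilyl)oxy]propyl}phosphonium bromide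
Conditions: Et3SiCl, imidazole, CH2Cl2, rt
Reagents that add atoms: chlorotriethylsilane, CC[Si](CC)(CC)Cl
Why: Silyl ether formation at the primary alcohol with imidazole as base; the phosphonium centre is inert.

Step 5
Reactants: 10 triphenyl{3-[(triethylsilyl)oxy]propyl}phosphonium bromide
Product: 13 methyl 4-[(triethylsilyl)oxy]-2-(triphenylphosphoranylidene)butanoate, via non-stabilised ylide 11 (not isolated), via acylphosphonium chloride 12 (not isolated)
Conditions: NaN(SiMe3)2 (1.0 equiv), THF, −78 → 0 °C; ClCO2Me (1.0 equiv), −78 °C; NaN(SiMe3)2 (1.0 equiv), −78 °C → rt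
Reagents that add atoms: methyl chloroformate, COC(=O)Cl
Why: Bestmann acylation of a phosphorus ylide, the non-stabilised ylide being C-acylated by the chloroformate and the acylphosphonium salt then deprotonated to the isolable ester-stabilised ylide.

Step 6
Reactants: 8 (4E)-5-iodo-4-{[(4-methoxybenzyl)oxy]methyl}pent-4-enal; 13 methyl 4-[(triethylsilyl)oxy]-2-(triphenylphosphoranylidene)butanoate
Product: 14 methyl (2E,6E)-7-iodo-6-{[(4-methoxybenzyl)oxy]methyl}-2-{2-[(triethylsilyl)oxy]ethyl}hepta-2,6-dienoate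
Conditions: toluene, 80 °C
Reagents that add atoms: none
Why: Wittig olefination with an α-substituted ester-stabilised ylide, whose reversible oxaphosphetane formation should give the (E)-enoate with the ester carbon C14 trans to C2, so that C9 is cis to C2 as the ring requires.

Step 7
Reactants: 14 methyl (2E,6E)-7-iodo-6-{[(4-methoxybenzyl)oxy]methyl}-2-{2-[(triethylsilyl)oxy]ethyl}hepta-2,6-dienoate
Product: 15 (2E,6E)-7-iodo-6-{[(4-methoxybenzyl)oxy]methyl}-2-{2-[(triethylsilyl)oxy]ethyl}hepta-2,6-dien-1-ol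
Conditions: iBu2AlH (2.5 equiv), CH2Cl2, −78 °C
Reagents that add atoms: none
Why: 1,2-Reduction of the conjugated ester to the allylic alcohol by iBu2AlH at low temperature; the silyl ether, the PMB ether and the alkenyl iodide are inert and the alkene geometry is untouched.

Step 8
Reactants: 15 (2E,6E)-7-iodo-6-{[(4-methoxybenzyl)oxy]methyl}-2-{2-[(triethylsilyl)oxy]ethyl}hepta-2,6-dien-1-ol
Product: 16 tert-butyl{[(2E,6E)-7-iodo-6-{[(4-methoxybenzyl)oxy]methyl}-2-{2-[(triethylsilyl)oxy]ethyl}hepta-2,6-dien-1-yl]oxy}dimethylsilane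
Conditions: tBuMe2SiCl, imidazole, CH2Cl2, 0 °C → rt
Reagents that add atoms: tert-butyldimethylsilyl chloride, CC(C)(C)[Si](C)(C)Cl
Why: Silyl ether formation at the primary allylic alcohol, giving the O14 protecting group that lasts until step 18.

Step 9
Reactants: 16 tert-butyl{[(2E,6E)-7-iodo-6-{[(4-methoxybenzyl)oxy]methyl}-2-{2-[(triethylsilyl)oxy]ethyl}hepta-2,6-dien-1-yl]oxy}dimethylsilane
Product: 17 (3E,7E)-3-{[(tert-butyldimethylsilyl)oxy]methyl}-8-iodo-7-{[(4-methoxybenzyl)oxy]methyl}octa-3,7-dien-1-ol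
Conditions: pyridinium p-toluenesulfonate (PPTS, 0.1 equiv), MeOH/CH2Cl2 1:1, 0 °C
Reagents that add atoms: none
Why: Acid-catalysed methanolysis, in which a primary triethylsilyl ether is cleaved much faster than the primary tert-butyldimethylsilyl ether, so that only O8 is freed.

Step 10
Reactants: 17 (3E,7E)-3-{[(tert-butyldimethylsilyl)oxy]methyl}-8-iodo-7-{[(4-methoxybenzyl)oxy]methyl}octa-3,7-dien-1-ol
Product: 18 (3E,7E)-3-{[(tert-butyldimethylsilyl)oxy]methyl}-8-iodo-7-{[(4-methoxybenzyl)oxy]methyl}octa-3,7-dienal (C8 aldehyde)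
Conditions: Dess–Martin periodinane (1.3 equiv), pyridine (3 equiv), CH2Cl2, 0 °C; used crude at once
Reagents that add atoms: none
Why: Dess–Martin oxidation under buffered, non-enolising conditions should give the β,γ-unsaturated aldehyde without migration of C1=C10 into conjugation.

Step 11
Reactants: 19 (R)-4-benzyl-1,3-thiazolidine-2-thione; 20 methyl 4-chloro-4-oxobutanoate
Product: 21 methyl 4-[(4R)-4-benzyl-2-thioxo-1,3-thiazolidin-3-yl]-4-oxobutanoate
Conditions: Et3N, 4-(dimethylamino)pyridine (DMAP, cat.), CH2Cl2, 0 °C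
Reagents that add atoms: none
Why: N-Acylation of the thiazolidinethione by the acid chloride with an amine base; the auxiliary stereocentre is not involved.

Step 12
Reactants: 21 methyl 4-[(4R)-4-benzyl-2-thioxo-1,3-thiazolidin-3-yl]-4-oxobutanoate; 18 (3E,7E)-3-{[(tert-butyldimethylsilyl)oxy]methyl}-8-iodo-7-{[(4-methoxybenzyl)oxy]methyl}octa-3,7-dienal
Product: 23 methyl (3R,4S,6E,10E)-3-{[(4R)-4-benzyl-2-thioxo-1,3-thiazolidin-3-yl]carbonyl}-6-{[(tert-butyldimethylsilyl)oxy]methyl}-4-hydroxy-11-iodo-10-{[(4-methoxybenzyl)oxy]methyl}undeca-6,10-dienoate (syn adduct; 7R and 8S in skeleton locants), via chlorotitanium enolate 22 (not isolated)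
Conditions: TiCl4 (1.05 equiv), iPr2NEt (1.1 equiv), N-methyl-2-pyrrolidinone (1.0 equiv), CH2Cl2, 0 °C; 18, −78 → 0 °C
Reagents that add atoms: none
Why: Crimmins titanium aldol in its Evans-syn mode: soft enolisation gives the chlorotitanium (Z)-enolate, N-methyl-2-pyrrolidinone keeps the thiocarbonyl off titanium so that a non-chelated chair Zimmerman–Traxler transition state operates, and the aldehyde adds to the enolate face remote from the benzyl group, setting C7 (R) and C8 (S) syn.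

Step 13
Reactants: 23 methyl (3R,4S,6E,10E)-3-{[(4R)-4-benzyl-2-thioxo-1,3-thiazolidin-3-yl]carbonyl}-6-{[(tert-butyldimethylsilyl)oxy]methyl}-4-hydroxy-11-iodo-10-{[(4-methoxybenzyl)oxy]methyl}undeca-6,10-dienoate
Product: 24 methyl (3R,4S,6E,10E)-3-{[(4R)-4-benzyl-2-thioxo-1,3-thiazolidin-3-yl]carbonyl}-4-[(tert-butyldimethylsilyl)oxy]-6-{[(tert-butyldimethylsilyl)oxy]methyl}-11-iodo-10-{[(4-methoxybenzyl)oxy]methyl}undeca-6,10-dienoate
Conditions: tBuMe2SiOTf, 2,6-lutidine, CH2Cl2, −78 → 0 °C, on the crude adduct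
Reagents that add atoms: tert-butyldimethylsilyl trifluoromethanesulfonate, CC(C)(C)[Si](C)(C)OS(=O)(=O)C(F)(F)F
Why: Silylation of the hindered secondary alcohol with a silyl triflate and a hindered pyridine base, done without delay so that O8 cannot lactonise onto the C12 ester.

Step 14
Reactants: 24 methyl (3R,4S,6E,10E)-3-{[(4R)-4-benzyl-2-thioxo-1,3-thiazolidin-3-yl]carbonyl}-4-[(tert-butyldimethylsilyl)oxy]-6-{[(tert-butyldimethylsilyl)oxy]methyl}-11-iodo-10-{[(4-methoxybenzyl)oxy]methyl}undeca-6,10-dienoate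
Product: 25 methyl (3R,4S,6E,10E)-4-[(tert-butyldimethylsilyl)oxy]-6-{[(tert-butyldimethylsilyl)oxy]methyl}-3-formyl-11-iodo-10-{[(4-methoxybenzyl)oxy]methyl}undeca-6,10-dienoate (open-chain iodo-dienyl aldehyde ester; 7R and 8S)
Conditions: iBu2AlH (1.1 equiv, added until the yellow colour fades), CH2Cl2, −78 °C
Reagents that add atoms: none
Why: Direct reduction of an N-acylthiazolidinethione to the aldehyde (Nagao–Crimmins), in which the activated thioimide carbonyl takes up hydride much faster than the methyl ester and the tetrahedral aluminate collapses only on work-up, so that C6 stops at the aldehyde and C7 is not epimerised.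

Step 15
Reactants: 25 methyl (3R,4S,6E,10E)-4-[(tert-butyldimethylsilyl)oxy]-6-{[(tert-butyldimethylsilyl)oxy]methyl}-3-formyl-11-iodo-10-{[(4-methoxybenzyl)oxy]methyl}undeca-6,10-dienoate
Product: 28 (1(10)E,4E,6R,7S,8S)-8,14-bis[(tert-butyldimethylsilyl)oxy]-15-[(4-methoxybenzyl)oxy]-13-norgermacra-1(10),4-dien-12,6-olide (trans-fused cyclodecadieno-γ-lactone; C11 is CH2), via alkenylchromium species 26 (not isolated), via macrocyclic hydroxy ester 27 (not isolated)
Conditions: CrCl2 (15 equiv), NiCl2 (1 mol % of the CrCl2), DMSO/THF 3:1, 0.003 M, slow addition of 25, rt; aq. work-up, then pyridinium p-toluenesulfonate (PPTS, cat.), CH2Cl2, rt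
Reagents that add atoms: none
Why: Nozaki–Hiyama–Kishi reaction: zerovalent nickel formed in situ inserts into the C5–I bond, the alkenyl group passes to trivalent chromium and the alkenylchromium adds to the C6 aldehyde with retention of the C4=C5 geometry; the closest known reaction type is the NHK alkenyl iodide–aldehyde macrocyclisation used for medium and large carbocycles. The ten-membered ring closes by direct 10-exo-trig attack of C5 on the carbonyl, helped by the two ring-cis trisubstituted alkenes that bring the chain ends together, and the γ-lactone then closes by 5-exo-trig attack of the C6 alkoxide on the C12 methyl ester with loss of methanol. C6 is set by the adjacent C7 stereocentre: Felkin–Anh addition anti to the large C8 branch places O6 syn to C11 along the C5–C8 backbone, which is the 6R configuration and the one that gives the trans-fused lactone. The step needs chemoselectivity for the aldehyde over the ester, the silyl ethers and the PMB ether, which the low basicity of organochromium reagents provides, and it must leave C7 untouched, which the neutral medium ensures. Ring closure over oligomerisation is secured by slow addition of 25 to excess CrCl2 at high dilution.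

Step 16
Reactants: 28 (1(10)E,4E,6R,7S,8S)-8,14-bis[(tert-butyldimethylsilyl)oxy]-15-[(4-methoxybenzyl)oxy]-13-norgermacra-1(10),4-dien-12,6-olide
Product: 30 (1(10)E,4E,6R,7S,8S)-8,14-bis[(tert-butyldimethylsilyl)oxy]-13-(dimethylamino)-15-[(4-methoxybenzyl)oxy]germacra-1(10),4-dien-12,6-olide (C11 epimers), via lithium enolate 29 (not isolated)
Conditions: LiN(iPr)2 (1.5 equiv), THF, −78 °C; Eschenmoser's salt (Me2N=CH2 iodide), −78 → 0 °C
Reagents that add atoms: N,N-dimethylmethyleneiminium iodide (Eschenmoser's salt), C=[N+](C)C.[I-]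
Why: Mannich reaction of the lactone lithium enolate with Eschenmoser's salt introduces C13 at C11; the new C11 stereocentre is of no consequence because it becomes trigonal in step 17.

Step 17
Reactants: 30 (1(10)E,4E,6R,7S,8S)-8,14-bis[(tert-butyldimethylsilyl)oxy]-13-(dimethylamino)-15-[(4-methoxybenzyl)oxy]germacra-1(10),4-dien-12,6-olide
Product: 32 (1(10)E,4E,6R,7S,8S)-8,14-bis[(tert-butyldimethylsilyl)oxy]-15-[(4-methoxybenzyl)oxy]germacra-1(10),4,11(13)-trien-12,6-olide, via trimethylammonium iodide 31 (not isolated)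
Conditions: MeI, MeOH, rt; then sat. aq. NaHCO3, CH2Cl2, rt
Reagents that add atoms: none
Why: Exhaustive N-methylation followed by base-induced Hofmann-type (E1cB) elimination of trimethylamine should give the α-methylene lactone.

Step 18
Reactants: 32 (1(10)E,4E,6R,7S,8S)-8,14-bis[(tert-butyldimethylsilyl)oxy]-15-[(4-methoxybenzyl)oxy]germacra-1(10),4,11(13)-trien-12,6-olide
Product: 33 (1(10)E,4E,6R,7R,8S)-8,14-dihydroxy-15-[(4-methoxybenzyl)oxy]germacra-1(10),4,11(13)-trien-12,6-olide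
Conditions: HF·pyridine, pyridine, THF, 0 °C → rt
Reagents that add atoms: none
Why: Fluoride-mediated cleavage of both silyl ethers under buffered, non-basic conditions, which avoids an O8 alkoxide that could translactonise onto C12 or add to the methylene lactone.

Step 19
Reactants: 33 (1(10)E,4E,6R,7R,8S)-8,14-dihydroxy-15-[(4-methoxybenzyl)oxy]germacra-1(10),4,11(13)-trien-12,6-olide
Product: 34 (1(10)E,4E,6R,7R,8S)-14-acetoxy-8-hydroxy-15-[(4-methoxybenzyl)oxy]germacra-1(10),4,11(13)-trien-12,6-olide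
Conditions: AcCl (1.1 equiv), 2,4,6-collidine, CH2Cl2, −78 °C
Reagents that add atoms: acetyl chloride, CC(Cl)=O
Why: Chemoselective acylation, acetyl chloride with a hindered pyridine base at low temperature acetylating the primary allylic C14 hydroxyl far faster than the hindered secondary C8 hydroxyl.

Step 20
Reactants: 35 ethyl 2-(hydroxymethyl)acrylate
Product: 36 ethyl 2-{[(tert-butyldimethylsilyl)oxy]methyl}acrylate
Conditions: tBuMe2SiCl, imidazole, CH2Cl2, 0 °C → rt
Reagents that add atoms: tert-butyldimethylsilyl chloride, CC(C)(C)[Si](C)(C)Cl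
Why: Silyl ether formation at the primary alcohol, so that the acid can later be activated without self-esterification.

Step 21
Reactants: 36 ethyl 2-{[(tert-butyldimethylsilyl)oxy]methyl}acrylate
Product: 37 2-{[(tert-butyldimethylsilyl)oxy]methyl}acrylic acid
Conditions: LiOH·H2O, THF/H2O, 0 °C → rt; 1 M HCl to pH 4
Reagents that add atoms: lithium hydroxide, [Li+].[OH-]
Why: Saponification of the ethyl ester by hydroxide at low temperature; the primary silyl ether survives and mild acidification frees the acid.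

Step 22
Reactants: 34 (1(10)E,4E,6R,7R,8S)-14-acetoxy-8-hydroxy-15-[(4-methoxybenzyl)oxy]germacra-1(10),4,11(13)-trien-12,6-olide; 37 2-{[(tert-butyldimethylsilyl)oxy]methyl}acrylic acid
Product: 39 (1(10)E,4E,6R,7R,8S)-14-acetoxy-8-({2-[(tert-butyldimethylsilyloxy)methyl]acryloyl}oxy)-15-[(4-methoxybenzyl)oxy]germacra-1(10),4,11(13)-trien-12,6-olide, via mixed anhydride 38 (not isolated)
Conditions: 37, 2,4,6-trichlorobenzoyl chloride, Et3N, toluene, rt; then 34, 4-(dimethylamino)pyridine (DMAP), toluene, rt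
Reagents that add atoms: none
Why: Yamaguchi esterification, the mixed anhydride being attacked at the acryloyl carbonyl by the C8 hydroxyl under nucleophilic catalysis; acylation at oxygen leaves the C8 configuration unchanged.

Step 23
Reactants: 39 (1(10)E,4E,6R,7R,8S)-14-acetoxy-8-({2-[(tert-butyldimethylsilyloxy)methyl]acryloyl}oxy)-15-[(4-methoxybenzyl)oxy]germacra-1(10),4,11(13)-trien-12,6-olide
Product: 40 (1(10)E,4E,6R,7R,8S)-14-acetoxy-8-({2-[(tert-butyldimethylsilyloxy)methyl]acryloyl}oxy)-15-hydroxygermacra-1(10),4,11(13)-trien-12,6-olide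
Conditions: DDQ (1.3 equiv), CH2Cl2/pH 7 buffer 10:1, 0 °C
Reagents that add atoms: none
Why: Oxidative cleavage of the 4-methoxybenzyl ether by DDQ (benzylic hydride abstraction, then hydrolysis of the oxocarbenium ion), to which the esters, the silyl ether and the electron-poor alkenes are inert.

Step 24
Reactants: 40 (1(10)E,4E,6R,7R,8S)-14-acetoxy-8-({2-[(tert-butyldimethylsilyloxy)methyl]acryloyl}oxy)-15-hydroxygermacra-1(10),4,11(13)-trien-12,6-olide
Product: 41 (1(10)E,4E,6R,7R,8S)-14-acetoxy-8-({2-[(tert-butyldimethylsilyloxy)methyl]acryloyl}oxy)-15-oxogermacra-1(10),4,11(13)-trien-12,6-olide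
Conditions: MnO2 (excess), CH2Cl2, rt
Reagents that add atoms: none
Why: MnO2 oxidation of the primary allylic alcohol to the conjugated aldehyde, selective for allylic alcohols and expected to leave the C4=C5 geometry unchanged.

Step 25
Reactants: 41 (1(10)E,4E,6R,7R,8S)-14-acetoxy-8-({2-[(tert-butyldimethylsilyloxy)methyl]acryloyl}oxy)-15-oxogermacra-1(10),4,11(13)-trien-12,6-olide
Product: 42 (1(10)E,4E,6R,7R,8S)-14-acetoxy-8-{[2-(hydroxymethyl)acryloyl]oxy}-15-oxogermacra-1(10),4,11(13)-trien-12,6-olide (target)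
Conditions: HF·pyridine, pyridine, THF, 0 °C
Reagents that add atoms: none
Why: Fluoride cleavage of the remaining primary silyl ether under buffered conditions compatible with the enal, the acetate, the acrylate and the methylene lactone should give the target.

Compound list
1 | prop-2-yn-1-ol (propargyl alcohol) | C#CCO | starting material
2 | 1-methoxy-4-[(prop-2-yn-1-yloxy)methyl]benzene | C#CCOCc1ccc(OC)cc1 | intermediate
3 | 2-(2-bromoethyl)-1,3-dioxolane | BrCCC1OCCO1 | starting material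
4 | [2-(1,3-dioxolan-2-yl)ethyl]magnesium bromide (not isolated) | Br[Mg]CCC1OCCO1 | intermediate
5 | [2-(1,3-dioxolan-2-yl)ethyl]copper as its MgBr2 complex (not isolated) | [Cu]CCC1OCCO1 | intermediate
6 | (E)-alkenylcopper adduct with copper at C5 cis to the C3 chain (not isolated) | [Cu]/C=C(\CCC1OCCO1)COCc1ccc(OC)cc1 | intermediate
7 | 2-[(3E)-4-iodo-3-{[(4-methoxybenzyl)oxy]methyl}but-3-en-1-yl]-1,3-dioxolane | I/C=C(\CCC1OCCO1)COCc1ccc(OC)cc1 | intermediate
8 | (4E)-5-iodo-4-{[(4-methoxybenzyl)oxy]methyl}pent-4-enal | O=CCC/C(COCc1ccc(OC)cc1)=C\I | intermediate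
9 | (3-hydroxypropyl)triphenylphosphonium bromide | OCCC[P+](c1ccccc1)(c1ccccc1)c1ccccc1.[Br-] | starting material
10 | triphenyl{3-[(triethylsilyl)oxy]propyl}phosphonium bromide | CC[Si](CC)(CC)OCCC[P+](c1ccccc1)(c1ccccc1)c1ccccc1.[Br-] | intermediate
11 | triphenyl{3-[(triethylsilyl)oxy]propylidene}phosphorane (not isolated) | CC[Si](CC)(CC)OCCC=P(c1ccccc1)(c1ccccc1)c1ccccc1 | intermediate
12 | [1-methoxy-1-oxo-4-(triethylsilyloxy)butan-2-yl]triphenylphosphonium chloride (not isolated) | COC(=O)C(CCO[Si](CC)(CC)CC)[P+](c1ccccc1)(c1ccccc1)c1ccccc1.[Cl-] | intermediate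
13 | methyl 4-[(triethylsilyl)oxy]-2-(triphenylphosphoranylidene)butanoate | COC(=O)C(CCO[Si](CC)(CC)CC)=P(c1ccccc1)(c1ccccc1)c1ccccc1 | intermediate
14 | methyl (2E,6E)-7-iodo-6-{[(4-methoxybenzyl)oxy]methyl}-2-{2-[(triethylsilyl)oxy]ethyl}hepta-2,6-dienoate | COC(=O)/C(CCO[Si](CC)(CC)CC)=C/CC/C(COCc1ccc(OC)cc1)=C\I | intermediate
15 | (2E,6E)-7-iodo-6-{[(4-methoxybenzyl)oxy]methyl}-2-{2-[(triethylsilyl)oxy]ethyl}hepta-2,6-dien-1-ol | OC/C(CCO[Si](CC)(CC)CC)=C/CC/C(COCc1ccc(OC)cc1)=C\I | intermediate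
16 | tert-butyl{[(2E,6E)-7-iodo-6-{[(4-methoxybenzyl)oxy]methyl}-2-{2-[(triethylsilyl)oxy]ethyl}hepta-2,6-dien-1-yl]oxy}dimethylsilane | CC(C)(C)[Si](C)(C)OC/C(CCO[Si](CC)(CC)CC)=C/CC/C(COCc1ccc(OC)cc1)=C\I | intermediate
17 | (3E,7E)-3-{[(tert-butyldimethylsilyl)oxy]methyl}-8-iodo-7-{[(4-methoxybenzyl)oxy]methyl}octa-3,7-dien-1-ol | OCC/C(CO[Si](C)(C)C(C)(C)C)=C\CC/C(COCc1ccc(OC)cc1)=C\I | intermediate
18 | (3E,7E)-3-{[(tert-butyldimethylsilyl)oxy]methyl}-8-iodo-7-{[(4-methoxybenzyl)oxy]methyl}octa-3,7-dienal | O=CC/C(CO[Si](C)(C)C(C)(C)C)=C\CC/C(COCc1ccc(OC)cc1)=C\I | intermediate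
19 | (R)-4-benzyl-1,3-thiazolidine-2-thione | S=C1N[C@H](Cc2ccccc2)CS1 | starting material
20 | methyl 4-chloro-4-oxobutanoate | COC(=O)CCC(=O)Cl | starting material
21 | methyl 4-[(4R)-4-benzyl-2-thioxo-1,3-thiazolidin-3-yl]-4-oxobutanoate | COC(=O)CCC(=O)N1C(=S)SC[C@H]1Cc1ccccc1 | intermediate
22 | chlorotitanium (Z)-enolate of 21 (not isolated) | COC(=O)C/C=C(\O[Ti](Cl)(Cl)Cl)N1C(=S)SC[C@H]1Cc1ccccc1 | intermediate
23 | methyl (3R,4S,6E,10E)-3-{[(4R)-4-benzyl-2-thioxo-1,3-thiazolidin-3-yl]carbonyl}-6-{[(tert-butyldimethylsilyl)oxy]methyl}-4-hydroxy-11-iodo-10-{[(4-methoxybenzyl)oxy]methyl}undeca-6,10-dienoate | S=C1SC[C@@H](Cc2ccccc2)N1C(=O)[C@H](CC(=O)OC)[C@@H](O)C/C(CO[Si](C)(C)C(C)(C)C)=C\CC/C(COCc1ccc(OC)cc1)=C\I | intermediate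
24 | methyl (3R,4S,6E,10E)-3-{[(4R)-4-benzyl-2-thioxo-1,3-thiazolidin-3-yl]carbonyl}-4-[(tert-butyldimethylsilyl)oxy]-6-{[(tert-butyldimethylsilyl)oxy]methyl}-11-iodo-10-{[(4-methoxybenzyl)oxy]methyl}undeca-6,10-dienoate | S=C1SC[C@@H](Cc2ccccc2)N1C(=O)[C@H](CC(=O)OC)[C@@H](O[Si](C)(C)C(C)(C)C)C/C(CO[Si](C)(C)C(C)(C)C)=C\CC/C(COCc1ccc(OC)cc1)=C\I | intermediate
25 | methyl (3R,4S,6E,10E)-4-[(tert-butyldimethylsilyl)oxy]-6-{[(tert-butyldimethylsilyl)oxy]methyl}-3-formyl-11-iodo-10-{[(4-methoxybenzyl)oxy]methyl}undeca-6,10-dienoate | O=C[C@H](CC(=O)OC)[C@@H](O[Si](C)(C)C(C)(C)C)C/C(CO[Si](C)(C)C(C)(C)C)=C\CC/C(COCc1ccc(OC)cc1)=C\I | intermediate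
26 | C5 alkenylchromium dichloride derived from 25 with geometry retained (not isolated) | O=C[C@H](CC(=O)OC)[C@@H](O[Si](C)(C)C(C)(C)C)C/C(CO[Si](C)(C)C(C)(C)C)=C\CC/C(COCc1ccc(OC)cc1)=C\[Cr](Cl)Cl | intermediate
27 | methyl (1(10)E,4E,6R,7S,8S)-8,14-bis[(tert-butyldimethylsilyl)oxy]-6-hydroxy-15-[(4-methoxybenzyl)oxy]-13-norgermacra-1(10),4-dien-12-oate (formed as its chromium alkoxide; not isolated) | CC(C)(C)[Si](C)(C)O[C@H]1C/C(CO[Si](C)(C)C(C)(C)C)=C\CC/C(COCc2ccc(OC)cc2)=C\[C@@H](O)[C@@H]1CC(=O)OC | intermediate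
28 | (1(10)E,4E,6R,7S,8S)-8,14-bis[(tert-butyldimethylsilyl)oxy]-15-[(4-methoxybenzyl)oxy]-13-norgermacra-1(10),4-dien-12,6-olide | CC(C)(C)[Si](C)(C)O[C@H]1C/C(CO[Si](C)(C)C(C)(C)C)=C\CC/C(COCc3ccc(OC)cc3)=C\[C@H]2OC(=O)C[C@H]12 | intermediate
29 | lithium enolate of 28 across C11–C12 (not isolated) | CC(C)(C)[Si](C)(C)O[C@H]1C/C(CO[Si](C)(C)C(C)(C)C)=C\CC/C(COCc3ccc(OC)cc3)=C\[C@H]2OC([O-])=C[C@H]12.[Li+] | intermediate
30 | (1(10)E,4E,6R,7S,8S)-8,14-bis[(tert-butyldimethylsilyl)oxy]-13-(dimethylamino)-15-[(4-methoxybenzyl)oxy]germacra-1(10),4-dien-12,6-olide (C11 epimers) | CC(C)(C)[Si](C)(C)O[C@H]1C/C(CO[Si](C)(C)C(C)(C)C)=C\CC/C(COCc3ccc(OC)cc3)=C\[C@H]2OC(=O)C(CN(C)C)[C@H]12 | intermediate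
31 | trimethylammonium iodide of 30 (not isolated) | CC(C)(C)[Si](C)(C)O[C@H]1C/C(CO[Si](C)(C)C(C)(C)C)=C\CC/C(COCc3ccc(OC)cc3)=C\[C@H]2OC(=O)C(C[N+](C)(C)C)[C@H]12.[I-] | intermediate
32 | (1(10)E,4E,6R,7S,8S)-8,14-bis[(tert-butyldimethylsilyl)oxy]-15-[(4-methoxybenzyl)oxy]germacra-1(10),4,11(13)-trien-12,6-olide | CC(C)(C)[Si](C)(C)O[C@H]1C/C(CO[Si](C)(C)C(C)(C)C)=C\CC/C(COCc3ccc(OC)cc3)=C\[C@H]2OC(=O)C(=C)[C@H]12 | intermediate
33 | (1(10)E,4E,6R,7R,8S)-8,14-dihydroxy-15-[(4-methoxybenzyl)oxy]germacra-1(10),4,11(13)-trien-12,6-olide | O[C@H]1C/C(CO)=C\CC/C(COCc3ccc(OC)cc3)=C\[C@H]2OC(=O)C(=C)[C@H]12 | intermediate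
34 | (1(10)E,4E,6R,7R,8S)-14-acetoxy-8-hydroxy-15-[(4-methoxybenzyl)oxy]germacra-1(10),4,11(13)-trien-12,6-olide | O[C@H]1C/C(COC(C)=O)=C\CC/C(COCc3ccc(OC)cc3)=C\[C@H]2OC(=O)C(=C)[C@H]12 | intermediate
35 | ethyl 2-(hydroxymethyl)acrylate | C=C(CO)C(=O)OCC | starting material
36 | ethyl 2-{[(tert-butyldimethylsilyl)oxy]methyl}acrylate | C=C(CO[Si](C)(C)C(C)(C)C)C(=O)OCC | intermediate
37 | 2-{[(tert-butyldimethylsilyl)oxy]methyl}acrylic acid | C=C(CO[Si](C)(C)C(C)(C)C)C(=O)O | intermediate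
38 | mixed anhydride of 37 and 2,4,6-trichlorobenzoic acid (not isolated) | C=C(CO[Si](C)(C)C(C)(C)C)C(=O)OC(=O)c1c(Cl)cc(Cl)cc1Cl | intermediate
39 | (1(10)E,4E,6R,7R,8S)-14-acetoxy-8-({2-[(tert-butyldimethylsilyloxy)methyl]acryloyl}oxy)-15-[(4-methoxybenzyl)oxy]germacra-1(10),4,11(13)-trien-12,6-olide | C=C(CO[Si](C)(C)C(C)(C)C)C(=O)O[C@H]1C/C(COC(C)=O)=C\CC/C(COCc3ccc(OC)cc3)=C\[C@H]2OC(=O)C(=C)[C@H]12 | intermediate
40 | (1(10)E,4E,6R,7R,8S)-14-acetoxy-8-({2-[(tert-butyldimethylsilyloxy)methyl]acryloyl}oxy)-15-hydroxygermacra-1(10),4,11(13)-trien-12,6-olide | C=C(CO[Si](C)(C)C(C)(C)C)C(=O)O[C@H]1C/C(COC(C)=O)=C\CC/C(CO)=C\[C@H]2OC(=O)C(=C)[C@H]12 | intermediate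
41 | (1(10)E,4E,6R,7R,8S)-14-acetoxy-8-({2-[(tert-butyldimethylsilyloxy)methyl]acryloyl}oxy)-15-oxogermacra-1(10),4,11(13)-trien-12,6-olide | C=C(CO[Si](C)(C)C(C)(C)C)C(=O)O[C@H]1C/C(COC(C)=O)=C\CC/C(C=O)=C\[C@H]2OC(=O)C(=C)[C@H]12 | intermediate
42 | (1(10)E,4E,6R,7R,8S)-14-acetoxy-8-{[2-(hydroxymethyl)acryloyl]oxy}-15-oxogermacra-1(10),4,11(13)-trien-12,6-olide | C=C(CO)C(=O)O[C@H]1C/C(COC(C)=O)=C\CC/C(C=O)=C\[C@H]2OC(=O)C(=C)[C@H]12 | target

Total step count: 25. Longest linear sequence: 20 steps (1–3, 6–10, 12–19, 22–25).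

Steps most likely to fail

1. Step 15. What may go wrong: addition to the C6 aldehyde from the wrong face, because the macrocyclic transition state can override Felkin–Anh control, alongside intermolecular coupling at insufficient dilution. Fallback: setting out from 25, the ring closure is run as before and the epimeric product, the cis-fused 6-epi lactone F1, is taken on. LiOH opens it to the γ-hydroxy acid F2, and a Mitsunobu lactonisation (PPh3, diisopropyl azodicarboxylate, toluene) activates the C6 hydroxyl and lets the C12 carboxylate displace it with inversion. This fixes C6 by substitution instead of by facial selectivity and returns to the route at 28.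

2. Step 2. What may go wrong: ether-directed addition in the reverse sense, which puts copper on C4 next to the CH2OPMB group and is followed by β-elimination to an allene. Fallback: setting out from 3 (as Grignard reagent 4) and commercial 3-(trimethylsilyl)prop-2-yn-1-ol, a CuI-catalysed anti-carbomagnesiation is used. The magnesium alkoxide chelate holds magnesium on the silylated carbon cis to CH2O, so the new chain ends up cis to silicon and protonation gives (E)-2-[2-(1,3-dioxolan-2-yl)ethyl]-3-(trimethylsilyl)prop-2-en-1-ol F3. Iododesilylation with N-iodosuccinimide proceeds with retention to (E)-2-[2-(1,3-dioxolan-2-yl)ethyl]-3-iodoprop-2-en-1-ol F4, and NaH with 4-methoxybenzyl chloride returns to the route at 7.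

3. Step 12. What may go wrong: isomerisation of the β,γ-unsaturated aldehyde into conjugation, lactonisation of the titanium aldolate onto the C12 ester, or eroded facial control because the ester competes for titanium. Fallback: setting out from 18, a boron aldol is used instead. (R)-4-Benzyl-2-oxazolidinone is N-acylated with 20 (n-BuLi, THF) to the oxazolidinone imide F5. Enolisation with Bu2BOTf and iPr2NEt and addition of 18 give, through the closed boron Zimmerman–Traxler transition state and without a free Lewis acid, the syn adduct F6. tBuMe2SiOTf and 2,6-lutidine give its silyl ether F7, LiSEt exchanges the auxiliary for the S-ethyl thioester F8, and iBu2AlH at −78 °C reduces the thioester to the aldehyde, returning to the route at 25.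

Further compounds
F1 | step 15 | (1(10)E,4E,6S,7S,8S)-8,14-bis[(tert-butyldimethylsilyl)oxy]-15-[(4-methoxybenzyl)oxy]-13-norgermacra-1(10),4-dien-12,6-olide (cis-fused 6-epimer of 28) | CC(C)(C)[Si](C)(C)O[C@H]1C/C(CO[Si](C)(C)C(C)(C)C)=C\CC/C(COCc3ccc(OC)cc3)=C\[C@@H]2OC(=O)C[C@H]12
F2 | step 15 | (1(10)E,4E,6S,7S,8S)-8,14-bis[(tert-butyldimethylsilyl)oxy]-6-hydroxy-15-[(4-methoxybenzyl)oxy]-13-norgermacra-1(10),4-dien-12-oic acid | CC(C)(C)[Si](C)(C)O[C@H]1C/C(CO[Si](C)(C)C(C)(C)C)=C\CC/C(COCc2ccc(OC)cc2)=C\[C@H](O)[C@@H]1CC(=O)O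
F3 | step 2 | (E)-2-[2-(1,3-dioxolan-2-yl)ethyl]-3-(trimethylsilyl)prop-2-en-1-ol | C[Si](C)(C)/C=C(\CCC1OCCO1)CO
F4 | step 2 | (E)-2-[2-(1,3-dioxolan-2-yl)ethyl]-3-iodoprop-2-en-1-ol | I/C=C(\CCC1OCCO1)CO
F5 | step 12 | methyl 4-[(4R)-4-benzyl-2-oxo-1,3-oxazolidin-3-yl]-4-oxobutanoate | COC(=O)CCC(=O)N1C(=O)OC[C@H]1Cc1ccccc1
F6 | step 12 | methyl (3R,4S,6E,10E)-3-{[(4R)-4-benzyl-2-oxo-1,3-oxazolidin-3-yl]carbonyl}-6-{[(tert-butyldimethylsilyl)oxy]methyl}-4-hydroxy-11-iodo-10-{[(4-methoxybenzyl)oxy]methyl}undeca-6,10-dienoate | O=C1OC[C@@H](Cc2ccccc2)N1C(=O)[C@H](CC(=O)OC)[C@@H](O)C/C(CO[Si](C)(C)C(C)(C)C)=C\CC/C(COCc1ccc(OC)cc1)=C\I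
F7 | step 12 | methyl (3R,4S,6E,10E)-3-{[(4R)-4-benzyl-2-oxo-1,3-oxazolidin-3-yl]carbonyl}-4-[(tert-butyldimethylsilyl)oxy]-6-{[(tert-butyldimethylsilyl)oxy]methyl}-11-iodo-10-{[(4-methoxybenzyl)oxy]methyl}undeca-6,10-dienoate | O=C1OC[C@@H](Cc2ccccc2)N1C(=O)[C@H](CC(=O)OC)[C@@H](O[Si](C)(C)C(C)(C)C)C/C(CO[Si](C)(C)C(C)(C)C)=C\CC/C(COCc1ccc(OC)cc1)=C\I
F8 | step 12 | methyl (3R,4S,6E,10E)-4-[(tert-butyldimethylsilyl)oxy]-6-{[(tert-butyldimethylsilyl)oxy]methyl}-3-[(ethylsulfanyl)carbonyl]-11-iodo-10-{[(4-methoxybenzyl)oxy]methyl}undeca-6,10-dienoate | CCSC(=O)[C@H](CC(=O)OC)[C@@H](O[Si](C)(C)C(C)(C)C)C/C(CO[Si](C)(C)C(C)(C)C)=C\CC/C(COCc1ccc(OC)cc1)=C\I
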